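**Retrosynthetic overview**

1. Locants used below: C1 = CH2OAc, C2=C3(CH3) = the E-alkene, C4 and C5 = the two chain CH2 groups, C6 = CHOH, C7 = the ring carbon that carries CH3 and the ring oxygen; ring A = the 6,7-dihydrooxepin-2(5H)-one.
2. Last disconnection, C5–C6: target ⇒ ring A aldehyde (C6 as CHO on C7) + [(E)-5-acetoxy-3-methylpent-3-enyl](trimethylsilylmethyl)zinc. A titanium/bis(sulfonamide)-catalysed enantioselective alkyl transfer forms the bond, sets C6 and ends the synthesis with no protecting group on either partner.
3. Enabling feature: C6 lies between the unbranched methylene C5 and the fully substituted ring carbon C7. A C6 aldehyde on ring A therefore has no α-hydrogen (no enolisation, no epimerisation), and its C7–O ring bond gives a Felkin–Anh preference for the required 6R face, matched to the catalyst.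
4. Ring A, the only ring, is closed before the union by ring-closing metathesis of a 2-(homoprenyl)acrylate of a tertiary alcohol; C7 comes from (R)-2-methylglycidol by allyl opening of the epoxide.
5. The zinc arm comes from silylated but-3-yn-1-ol by zirconium-catalysed carboalumination (E-alkene), zinc insertion into the derived primary iodide and capping of zinc with a non-transferable trimethylsilylmethyl group; the acrylic acid comes from diethyl malonate.

Key step: step 15

Remark on the chemistry: the facial preference of the titanium bis(sulfonamide) catalyst is assigned by analogy with simple aldehydes; should the opposite sense be found, the (1R,2R) ligand is used instead.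

**Route**

Step 1
Reactants: 1 diethyl malonate; 2 5-bromo-2-methylpent-2-ene
Product: 3 diethyl 2-(4-methylpent-3-en-1-yl)malonate
Conditions: NaOEt, EtOH, reflux (excess 1)
Reagents that add atoms: none
Why: Malonic ester alkylation, an SN2 displacement of the primary homoallylic bromide by the malonate anion, with excess malonate suppressing dialkylation.

Step 2
Reactants: 3 diethyl 2-(4-methylpent-3-en-1-yl)malonate
Product: 4 2-(4-methylpent-3-en-1-yl)malonic acid
Conditions: KOH, EtOH/H2O, reflux; then cold aq. HCl to pH 2, 0 °C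
Reagents that add atoms: potassium hydroxide, [K+].[OH-]
Why: Ester saponification, with cold acidification so that the diacid does not lactonise onto the trisubstituted alkene.

Step 3
Reactants: 4 2-(4-methylpent-3-en-1-yl)malonic acid
Product: 5 6-methyl-2-methylidenehept-5-enoic acid
Conditions: (CH2O)n, Et2NH, EtOAc, reflux
Reagents that add atoms: paraformaldehyde (as formaldehyde), C=O
Why: Mannich-type decarboxylative methylenation of a monosubstituted malonic acid, in which the aminomethylated diacid loses CO2 and diethylamine to give the 2-substituted acrylic acid.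

Step 4
Reactants: 6 (R)-2-methylglycidol
Product: 7 (S)-2-{[(4-methoxybenzyl)oxy]methyl}-2-methyloxirane
Conditions: NaH, 4-methoxybenzyl chloride, n-Bu4NI (cat.), THF/DMF, 0 °C → rt
Reagents that add atoms: 4-methoxybenzyl chloride, COc1ccc(CCl)cc1
Why: Williamson ether synthesis on the primary alkoxide; the quaternary stereocentre is not touched (a Payne shift of this alkoxide is degenerate) and the descriptor changes from R to S only through the priority rules.

Step 5
Reactants: 7 (S)-2-{[(4-methoxybenzyl)oxy]methyl}-2-methyloxirane; 8 allylmagnesium bromide (CH2=CHCH2MgBr)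
Product: 9 (S)-1-[(4-methoxybenzyl)oxy]-2-methylhex-5-en-2-ol
Conditions: CuI (10 mol%), THF, −40 → 0 °C; aq. NH4Cl
Reagents that add atoms: none
Why: Copper-catalysed SN2 opening of the 2,2-disubstituted epoxide at its unsubstituted carbon; the C–O bond at the stereocentre is not broken, so the tertiary carbinol (future C7) keeps its configuration.

Step 6
Reactants: 9 (S)-1-[(4-methoxybenzyl)oxy]-2-methylhex-5-en-2-ol; 5 6-methyl-2-methylidenehept-5-enoic acid
Product: 11 (S)-1-[(4-methoxybenzyl)oxy]-2-methylhex-5-en-2-yl 6-methyl-2-methylidenehept-5-enoate, via acid chloride 10 (not isolated)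
Conditions: 5, 1-chloro-N,N,2-trimethylprop-1-en-1-amine, CH2Cl2, 0 °C → rt; separately 9, n-BuLi, THF, −78 °C; then 10, −78 → 0 °C
Reagents that add atoms: none
Why: O-acylation of a lithium tertiary alkoxide by an acid chloride that is made under neutral conditions, so that no HCl adds to the trisubstituted alkene, while the PMB ether cannot migrate to the alkoxide.

Step 7
Reactants: 11 (S)-1-[(4-methoxybenzyl)oxy]-2-methylhex-5-en-2-yl 6-methyl-2-methylidenehept-5-enoate
Product: 12 (S)-7-{[(4-methoxybenzyl)oxy]methyl}-7-methyl-3-(4-methylpent-3-en-1-yl)-6,7-dihydrooxepin-2(5H)-one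
Conditions: second-generation Grubbs catalyst RuCl2(=CHPh)(PCy3)(H2IMes) (2 × 5 mol%), toluene (0.003 M), 80 °C
Reagents that add atoms: none
Why: Ring-closing metathesis, in which the catalyst loads on the monosubstituted alkene and closes onto the 1,1-disubstituted acrylate to give the seven-membered trisubstituted enoate, helped by the quaternary carbinol carbon (Thorpe–Ingold effect) and high dilution, while the trisubstituted side-chain alkene is too hindered to compete.

Step 8
Reactants: 12 (S)-7-{[(4-methoxybenzyl)oxy]methyl}-7-methyl-3-(4-methylpent-3-en-1-yl)-6,7-dihydrooxepin-2(5H)-one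
Product: 13 (S)-7-(hydroxymethyl)-7-methyl-3-(4-methylpent-3-en-1-yl)-6,7-dihydrooxepin-2(5H)-one
Conditions: DDQ, CH2Cl2/pH 7 buffer (10:1), 0 °C
Reagents that add atoms: none
Why: Oxidative cleavage of the electron-rich PMB ether by DDQ through the benzylic oxocarbenium ion, under neutral conditions that should leave the lactone and both alkenes intact.

Step 9
Reactants: 13 (S)-7-(hydroxymethyl)-7-methyl-3-(4-methylpent-3-en-1-yl)-6,7-dihydrooxepin-2(5H)-one
Product: 14 (S)-2-methyl-6-(4-methylpent-3-en-1-yl)-7-oxo-2,3,4,7-tetrahydrooxepine-2-carbaldehyde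
Conditions: Dess–Martin periodinane, pyridine, CH2Cl2, 0 °C → rt; used directly
Reagents that add atoms: none
Why: Dess–Martin oxidation of the primary alcohol under buffered non-aqueous conditions; the aldehyde has no α-hydrogen and so cannot epimerise.

Step 10
Reactants: 15 tert-butyl(but-3-yn-1-yloxy)dimethylsilane
Product: 17 (E)-5-[(tert-butyldimethylsilyl)oxy]-3-methylpent-2-en-1-ol, via alkenyldimethylalane 16 (not isolated)
Conditions: Me3Al, Cp2ZrCl2 (0.25 equiv), CH2Cl2, 0 °C → rt; then (CH2O)n, 0 °C → rt; aq. potassium sodium tartrate (KNaC4H4O6)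
Reagents that add atoms: trimethylaluminium, C[Al](C)C; paraformaldehyde (as formaldehyde), C=O
Why: Zirconium-catalysed carboalumination adds methyl and aluminium syn across the alkyne with aluminium at the terminal carbon, which fixes the E-trisubstituted alkene, and the alkenylalane then adds to formaldehyde with retention of geometry.

Step 11
Reactants: 17 (E)-5-[(tert-butyldimethylsilyl)oxy]-3-methylpent-2-en-1-ol
Product: 18 (E)-5-[(tert-butyldimethylsilyl)oxy]-3-methylpent-2-en-1-yl acetate
Conditions: Ac2O, pyridine, DMAP (cat.), CH2Cl2, 0 °C → rt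
Reagents that add atoms: acetic anhydride, CC(=O)OC(C)=O
Why: DMAP-catalysed acetylation of the primary allylic alcohol.

Step 12
Reactants: 18 (E)-5-[(tert-butyldimethylsilyl)oxy]-3-methylpent-2-en-1-yl acetate
Product: 19 (E)-5-hydroxy-3-methylpent-2-en-1-yl acetate
Conditions: HF·pyridine, THF/pyridine, 0 °C → rt
Reagents that add atoms: none
Why: Fluoride cleavage of the primary silyl ether under mildly acidic conditions, which should neither hydrolyse nor shift the acetate.

Step 13
Reactants: 19 (E)-5-hydroxy-3-methylpent-2-en-1-yl acetate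
Product: 20 (E)-5-iodo-3-methylpent-2-en-1-yl acetate
Conditions: I2, PPh3, imidazole, CH2Cl2, 0 °C
Reagents that add atoms: iodine, II
Why: Appel-type iodination, an SN2 attack of iodide on the alkoxyphosphonium ion under neutral conditions that spare the allylic acetate.

Step 14
Reactants: 20 (E)-5-iodo-3-methylpent-2-en-1-yl acetate
Product: 22 [(3E)-5-acetoxy-3-methylpent-3-en-1-yl][(trimethylsilyl)methyl]zinc, via alkylzinc iodide 21 (not isolated)
Conditions: Zn dust (activated with BrCH2CH2Br and Me3SiCl, cat.), THF, 40 °C; solution cannulated off excess Zn; then Me3SiCH2Li (1.0 equiv, pentane), added slowly at −80 °C; THF removed in vacuo, residue taken up in toluene and cannulated off LiI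
Reagents that add atoms: zinc, [Zn]; (trimethylsilyl)methyllithium, [Li]C[Si](C)(C)C
Why: Direct insertion of activated zinc into the primary carbon–iodine bond gives the ester-tolerant alkylzinc iodide without copper (so that no SN2′ attack on the allylic acetate is triggered), and transmetalation with (trimethylsilyl)methyllithium at −80 °C, which is much faster than attack on the acetate, gives the mixed diorganozinc in which the trimethylsilylmethyl group serves as a non-transferable ligand.

Step 15
Reactants: 14 (S)-2-methyl-6-(4-methylpent-3-en-1-yl)-7-oxo-2,3,4,7-tetrahydrooxepine-2-carbaldehyde; 22 [(3E)-5-acetoxy-3-methylpent-3-en-1-yl][(trimethylsilyl)methyl]zinc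
Product: 23 (2E,6R)-6-hydroxy-3-methyl-6-[(2S)-2-methyl-6-(4-methylpent-3-en-1-yl)-7-oxo-2,3,4,7-tetrahydrooxepin-2-yl]hex-2-en-1-yl acetate (target)
Conditions: 22 (1.6 equiv), Ti(OiPr)4 (2.0 equiv), (1S,2S)-1,2-bis(trifluoromethanesulfonamido)cyclohexane (10 mol%), toluene, −20 °C; then 14, −20 °C; sat. aq. NH4Cl
Reagents that add atoms: none
Why: The bis(sulfonamide) and Ti(OiPr)4 form a chiral titanium bis(sulfonamido) diisopropoxide that binds the aldehyde oxygen of 14, while the functionalised alkyl group of 22 passes from zinc through titanium to the carbonyl carbon and the trimethylsilylmethyl group, a poor migrating group, stays on zinc, so that the side-chain fragment is used once and not as two alkyl groups per zinc. The closest known reaction type is the titanium/bis(sulfonamide)-catalysed enantioselective addition of ester-bearing dialkylzinc and alkyl(trimethylsilylmethyl)zinc reagents to aliphatic and α-oxygenated aldehydes; no ring is closed. The new stereocentre C6 (R) is set by the ligand: the (1S,2S) enantiomer is chosen for delivery to the Re face, its (1R,2R) antipode being known to direct alkyl groups to the Si face of aldehydes. The resident centre C7 points the same way, since in the Felkin–Anh arrangement the C7–O ring bond lies anti to the incoming alkyl group, which then passes the C7 methyl group, so catalyst and substrate are matched. The step needs chemoselectivity for the aldehyde over the lactone carbonyl, the enoate β-carbon and the acetate groups, which the low nucleophilicity of carbon–zinc and carbon–titanium bonds at −20 °C secures, and the missing α-hydrogen of 14 excludes enolisation, aldol reaction and epimerisation. One operation thus forms the C5–C6 bond, sets C6, brings in the whole acetoxy side chain and gives the target directly.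

**Compound list**

1 | diethyl malonate | CCOC(=O)CC(=O)OCC | starting material
2 | 5-bromo-2-methylpent-2-ene | CC(C)=CCCBr | starting material
3 | diethyl 2-(4-methylpent-3-en-1-yl)malonate | CCOC(=O)C(CCC=C(C)C)C(=O)OCC | intermediate
4 | 2-(4-methylpent-3-en-1-yl)malonic acid | OC(=O)C(CCC=C(C)C)C(=O)O | intermediate
5 | 6-methyl-2-methylidenehept-5-enoic acid | C=C(CCC=C(C)C)C(=O)O | intermediate
6 | (R)-2-methylglycidol, (R)-(2-methyloxiran-2-yl)methanol | C[C@@]1(CO)CO1 | starting material
7 | (S)-2-{[(4-methoxybenzyl)oxy]methyl}-2-methyloxirane | C[C@@]1(COCc2ccc(OC)cc2)CO1 | intermediate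
8 | allylmagnesium bromide | C=CC[Mg]Br | starting material
9 | (S)-1-[(4-methoxybenzyl)oxy]-2-methylhex-5-en-2-ol | C[C@@](O)(COCc1ccc(OC)cc1)CCC=C | intermediate
10 | 6-methyl-2-methylidenehept-5-enoyl chloride | C=C(CCC=C(C)C)C(Cl)=O | intermediate (not isolated)
11 | (S)-1-[(4-methoxybenzyl)oxy]-2-methylhex-5-en-2-yl 6-methyl-2-methylidenehept-5-enoate | C[C@@](OC(=O)C(=C)CCC=C(C)C)(COCc1ccc(OC)cc1)CCC=C | intermediate
12 | (S)-7-{[(4-methoxybenzyl)oxy]methyl}-7-methyl-3-(4-methylpent-3-en-1-yl)-6,7-dihydrooxepin-2(5H)-one | C[C@@]1(COCc2ccc(OC)cc2)CCC=C(CCC=C(C)C)C(=O)O1 | intermediate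
13 | (S)-7-(hydroxymethyl)-7-methyl-3-(4-methylpent-3-en-1-yl)-6,7-dihydrooxepin-2(5H)-one | C[C@@]1(CO)CCC=C(CCC=C(C)C)C(=O)O1 | intermediate
14 | (S)-2-methyl-6-(4-methylpent-3-en-1-yl)-7-oxo-2,3,4,7-tetrahydrooxepine-2-carbaldehyde | C[C@@]1(C=O)CCC=C(CCC=C(C)C)C(=O)O1 | intermediate
15 | tert-butyl(but-3-yn-1-yloxy)dimethylsilane | C#CCCO[Si](C)(C)C(C)(C)C | starting material
16 | (E)-{4-[(tert-butyldimethylsilyl)oxy]-2-methylbut-1-en-1-yl}dimethylalane | C[Al](C)/C=C(\C)CCO[Si](C)(C)C(C)(C)C | intermediate (not isolated)
17 | (E)-5-[(tert-butyldimethylsilyl)oxy]-3-methylpent-2-en-1-ol | OC/C=C(\C)CCO[Si](C)(C)C(C)(C)C | intermediate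
18 | (E)-5-[(tert-butyldimethylsilyl)oxy]-3-methylpent-2-en-1-yl acetate | CC(=O)OC/C=C(\C)CCO[Si](C)(C)C(C)(C)C | intermediate
19 | (E)-5-hydroxy-3-methylpent-2-en-1-yl acetate | CC(=O)OC/C=C(\C)CCO | intermediate
20 | (E)-5-iodo-3-methylpent-2-en-1-yl acetate | CC(=O)OC/C=C(\C)CCI | intermediate
21 | [(3E)-5-acetoxy-3-methylpent-3-en-1-yl]zinc iodide | CC(=O)OC/C=C(\C)CC[Zn]I | intermediate (not isolated)
22 | [(3E)-5-acetoxy-3-methylpent-3-en-1-yl][(trimethylsilyl)methyl]zinc | CC(=O)OC/C=C(\C)CC[Zn]C[Si](C)(C)C | intermediate
23 | (2E,6R)-6-hydroxy-3-methyl-6-[(2S)-2-methyl-6-(4-methylpent-3-en-1-yl)-7-oxo-2,3,4,7-tetrahydrooxepin-2-yl]hex-2-en-1-yl acetate | CC(=O)OC/C=C(\C)CC[C@@H](O)[C@]1(C)CCC=C(CCC=C(C)C)C(=O)O1 | target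

**Step count**

Total: 15 steps. Longest linear sequence: 8 steps (steps 1, 2, 3, 6, 7, 8, 9, 15).

**Three steps most likely to fail**

1. Step 15. Alkyl transfer to the neopentyl-type aldehyde may be slow, so that reduction of the aldehyde by β-hydride transfer from the zinc reagent, an uncatalysed background addition promoted by residual lithium salts, or weak facial control takes over. The fallback sets out from 14 and 20 (step 14 is then not needed) and returns at 23. Iodide 20 should add to 14 as its alkylchromium species (CrCl2, catalytic cobalt phthalocyanine Co(C32H16N8), DMF, rt; Nozaki–Hiyama type addition) to give the C6-epimeric alcohol mixture F1. Oxidation with Dess–Martin periodinane should give the C6 ketone F2. Corey–Bakshi–Shibata reduction with (S)-2-methyl-CBS-oxazaborolidine and catecholborane (toluene, −78 °C), in which the quaternary C7 is the large and the CH2 chain the small substituent, should then deliver 23 with the 6R configuration.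

2. Step 7. Closure onto the electron-poor 1,1-disubstituted alkene may be slower than intermolecular metathesis at the terminal alkene, leading to oligomers and catalyst decay. The fallback sets out from 9 and returns at 12, and builds the ring alkene by olefination followed by lactonisation. Lemieux–Johnson cleavage of 9 (OsO4 cat., NaIO4, 2,6-lutidine, dioxane/H2O) should give (5S)-5-{[(4-methoxybenzyl)oxy]methyl}-5-methyloxolan-2-ol F3. Separately, alkylation of commercial methyl bis(2,2,2-trifluoroethyl)phosphonoacetate with bromide 2 (NaH, DMF) should give methyl 2-[bis(2,2,2-trifluoroethoxy)phosphoryl]-6-methylhept-5-enoate F4. Still–Gennari olefination of F3 with F4 (KN(SiMe3)2, 18-crown-6, THF, −78 °C) should give the Z-enoate methyl (2Z,6S)-6-hydroxy-7-[(4-methoxybenzyl)oxy]-6-methyl-2-(4-methylpent-3-en-1-yl)hept-2-enoate F5. Saponification (LiOH, THF/H2O) should give the seco acid (2Z,6S)-6-hydroxy-7-[(4-methoxybenzyl)oxy]-6-methyl-2-(4-methylpent-3-en-1-yl)hept-2-enoic acid F6, and Yamaguchi lactonisation (2,4,6-trichlorobenzoyl chloride, Et3N, then DMAP, toluene, high dilution) should close ring A to 12.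

3. Step 6. O-acylation of the hindered tertiary alkoxide may be incomplete, while the 2-substituted acryloyl chloride decomposes or polymerises. The fallback sets out from 9 and returns at 11, making the ester bond through a ketene and adding the side chain and the methylene group afterwards. Carbodiimide esterification of 9 with commercial 2-(diethoxyphosphoryl)acetic acid (DCC, CH2Cl2), which runs through a phosphonoketene and therefore acylates tertiary alcohols, should give (S)-1-[(4-methoxybenzyl)oxy]-2-methylhex-5-en-2-yl 2-(diethoxyphosphoryl)acetate F7. Alkylation with bromide 2 (NaH, DMSO, 60 °C) should give (S)-1-[(4-methoxybenzyl)oxy]-2-methylhex-5-en-2-yl 2-(diethoxyphosphoryl)-6-methylhept-5-enoate F8, and Horner–Wadsworth–Emmons reaction of F8 with aqueous formaldehyde (K2CO3, THF/H2O, rt) should give 11.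

**Further compounds**

F1 | step 15 | (2E)-6-hydroxy-3-methyl-6-[(2S)-2-methyl-6-(4-methylpent-3-en-1-yl)-7-oxo-2,3,4,7-tetrahydrooxepin-2-yl]hex-2-en-1-yl acetate, mixture of C6 epimers | CC(=O)OC/C=C(\C)CCC(O)[C@]1(C)CCC=C(CCC=C(C)C)C(=O)O1
F2 | step 15 | (2E)-3-methyl-6-[(2S)-2-methyl-6-(4-methylpent-3-en-1-yl)-7-oxo-2,3,4,7-tetrahydrooxepin-2-yl]-6-oxohex-2-en-1-yl acetate | CC(=O)OC/C=C(\C)CCC(=O)[C@]1(C)CCC=C(CCC=C(C)C)C(=O)O1
F3 | step 7 | (5S)-5-{[(4-methoxybenzyl)oxy]methyl}-5-methyloxolan-2-ol | C[C@@]1(COCc2ccc(OC)cc2)CCC(O)O1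
F4 | step 7 | methyl 2-[bis(2,2,2-trifluoroethoxy)phosphoryl]-6-methylhept-5-enoate | COC(=O)C(CCC=C(C)C)P(=O)(OCC(F)(F)F)OCC(F)(F)F
F5 | step 7 | methyl (2Z,6S)-6-hydroxy-7-[(4-methoxybenzyl)oxy]-6-methyl-2-(4-methylpent-3-en-1-yl)hept-2-enoate | COC(=O)/C(CCC=C(C)C)=C\CC[C@](C)(O)COCc1ccc(OC)cc1
F6 | step 7 | (2Z,6S)-6-hydroxy-7-[(4-methoxybenzyl)oxy]-6-methyl-2-(4-methylpent-3-en-1-yl)hept-2-enoic acid | OC(=O)/C(CCC=C(C)C)=C\CC[C@](C)(O)COCc1ccc(OC)cc1
F7 | step 6 | (S)-1-[(4-methoxybenzyl)oxy]-2-methylhex-5-en-2-yl 2-(diethoxyphosphoryl)acetate | C[C@@](OC(=O)CP(=O)(OCC)OCC)(COCc1ccc(OC)cc1)CCC=C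
F8 | step 6 | (S)-1-[(4-methoxybenzyl)oxy]-2-methylhex-5-en-2-yl 2-(diethoxyphosphoryl)-6-methylhept-5-enoate | C[C@@](OC(=O)C(CCC=C(C)C)P(=O)(OCC)OCC)(COCc1ccc(OC)cc1)CCC=C
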